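The cyclobutane is cut at the C1–C4 bond (C1 bears the free CO2H, C4 the catechol ring); this unfolds ring carbons C1–C4, with their alternating carboxyl/aryl pattern, into C3–C6 of a 4,6-diaryl-2-pyrone-5-carboxylate whose lactone carbonyl is the C1 carboxyl. That pattern is the feature the key step exploits: irradiation closes the cyclobutene of a 2-oxabicyclo[2.2.0]hexenone in one operation, with all four substituents in place. The precursor is pyrone 9, with benzyl-protected phenols and a tert-butyl ester, assembled from a β-keto ester and an arylpropiolate. Hydrogenation, epimerisation at C1 and C3, and esterification with (R)-danshensu, where the ring diastereomers are separated, complete the route.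

Key step: step 4

Remark: compounds 10–15 are racemic and are drawn as the enantiomer that leads to the target; ring carbons are numbered C1–C4 as in the target throughout; 1 and 5 are taken as catalogue chemicals and 16 as the free acid.

Step 1
Reactants: 1 methyl 3,4-bis(benzyloxy)benzoate; 2 tert-butyl acetate
Product: 4 tert-butyl 3-[3,4-bis(benzyloxy)phenyl]-3-oxopropanoate, via lithium enolate of tert-butyl acetate 3 (not isolated)
Conditions: LiN(SiMe3)2 (3.2 equiv), THF, −78 °C → 0 °C; then 1 M HCl
Reagents that add atoms: none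
Why: Crossed Claisen condensation, in which the preformed ester enolate acylates the non-enolisable aryl ester and the β-keto ester is drawn out of the equilibrium as its lithium enolate by the excess base.

Step 2
Reactants: 5 1-(benzyloxy)-4-iodobenzene; 6 ethyl propiolate
Product: 7 ethyl 3-[4-(benzyloxy)phenyl]prop-2-ynoate
Conditions: Pd(PPh3)2Cl2 (2 mol%), CuI (4 mol%), K2CO3 (2 equiv), THF, 65 °C (6 in excess)
Reagents that add atoms: none
Why: Sonogashira coupling of an aryl iodide with the terminal alkyne, run with carbonate in place of an amine so that no amine can add to the propiolate.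

Step 3
Reactants: 4 tert-butyl 3-[3,4-bis(benzyloxy)phenyl]-3-oxopropanoate; 7 ethyl 3-[4-(benzyloxy)phenyl]prop-2-ynoate
Product: 9 tert-butyl 6-[3,4-bis(benzyloxy)phenyl]-4-[4-(benzyloxy)phenyl]-2-oxo-2H-pyran-5-carboxylate, via open-chain Michael adduct 8 (not isolated)
Conditions: KOtBu (0.3 equiv), THF, 0 °C → 60 °C
Reagents that add atoms: none
Why: Michael addition of the β-keto ester enolate to the ynoate followed by lactonisation of the ketone enol oxygen onto the ethyl ester is the classical base-mediated 2-pyrone synthesis, and because the aryl ketone has no second enolisable position the pyrone is the only ring that can close, with the aryl groups at C4 and C6 and the ester at C5.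

Step 4
Reactants: 9 tert-butyl 6-[3,4-bis(benzyloxy)phenyl]-4-[4-(benzyloxy)phenyl]-2-oxo-2H-pyran-5-carboxylate
Product: 10 tert-butyl (1R,4S)-1-[3,4-bis(benzyloxy)phenyl]-5-[4-(benzyloxy)phenyl]-3-oxo-2-oxabicyclo[2.2.0]hex-5-ene-6-carboxylate (racemic)
Conditions: hν (365 nm), degassed EtOAc (5 mM), 5 °C; concentrated cold and used at once
Reagents that add atoms: none
Why: Excitation of the pyrone chromophore leads to a photochemically allowed, disrotatory 4π-electrocyclisation of the diene C3=C4–C5=C6, which forms the C3–C6 σ-bond (C1–C4 of the target) and leaves C4=C5 as the cyclobutene double bond. The closest known reaction is the light-induced valence isomerisation of 2-pyrone and of 2-pyrone-5-carboxylic (coumalic) esters to 2-oxabicyclo[2.2.0]hex-5-en-3-ones. The one ring closed is the cyclobutene, by 4π disrotatory electrocyclic closure, while the β-lactone is what is left of the pyranone ring. The two new stereocentres are the bridgeheads C1 and C4 of the bicycle, which the [2.2.0] ring fusion forces to be cis, so the relative configuration is fixed by geometry and the product is racemic. Regioselectivity is not in question because the pyrone offers a single diene whose ends already carry the catechol ring and the lactone carbonyl. The selectivity needed is chemoselectivity for closure over dimerisation, ring opening to a ketene and secondary photolysis of 10, and it should be secured by the fully substituted C4–C6 edge of 9 together with high dilution, an aprotic solvent and 365 nm light, which the diaryl pyrone should absorb and the cinnamate-like chromophore of 10 should not.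

Step 5
Reactants: 10 tert-butyl (1R,4S)-1-[3,4-bis(benzyloxy)phenyl]-5-[4-(benzyloxy)phenyl]-3-oxo-2-oxabicyclo[2.2.0]hex-5-ene-6-carboxylate
Product: 12 3-tert-butyl hydrogen (1S,2R,3R,4S)-4-(3,4-dihydroxyphenyl)-2-(4-hydroxyphenyl)cyclobutane-1,3-dicarboxylate (all four substituents cis; racemic), via saturated bicyclic lactone 11 (not isolated)
Conditions: H2 (1 atm), 10% Pd/C, EtOAc, 0 °C → rt; product kept under argon
Reagents that add atoms: none
Why: Heterogeneous catalytic hydrogenation adds H2 to the strained cyclobutene from the convex face (opposite the lactone ring) and then cleaves the benzylic, strain-activated lactone C–O bond by hydrogenolysis with inversion, the usual course for benzylic C–O bonds on palladium and in line with the one-pot reduction known for the photoisomers of coumalate esters, so that C2, C3 and C4 are set with all four substituents cis while the O-benzyl groups are lost in the same operation.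

Step 6
Reactants: 12 3-tert-butyl hydrogen (1S,2R,3R,4S)-4-(3,4-dihydroxyphenyl)-2-(4-hydroxyphenyl)cyclobutane-1,3-dicarboxylate
Product: 13 1-benzyl 3-tert-butyl (1S,2R,3R,4S)-4-[3,4-bis(benzyloxy)phenyl]-2-[4-(benzyloxy)phenyl]cyclobutane-1,3-dicarboxylate (all-cis; racemic)
Conditions: BnBr (4.5 equiv), K2CO3 (6 equiv), DMF, rt, argon
Reagents that add atoms: benzyl bromide, BrCc1ccccc1
Why: Williamson etherification of the three phenoxides and SN2 alkylation of the carboxylate restore the benzyl ethers and give the C1 benzyl ester in one operation, with no ring stereocentre expected to change (any early epimerisation runs in the direction wanted in step 7).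

Step 7
Reactants: 13 1-benzyl 3-tert-butyl (1S,2R,3R,4S)-4-[3,4-bis(benzyloxy)phenyl]-2-[4-(benzyloxy)phenyl]cyclobutane-1,3-dicarboxylate
Product: 14 1-benzyl 3-tert-butyl (1R,2R,3S,4S)-4-[3,4-bis(benzyloxy)phenyl]-2-[4-(benzyloxy)phenyl]cyclobutane-1,3-dicarboxylate (each ester trans to both aryl groups, aryl groups cis to each other; racemic)
Conditions: NaOBn (0.3 equiv, 1 M in BnOH), THF, rt → 50 °C
Reagents that add atoms: none
Why: Base-mediated epimerisation under thermodynamic control, in which reversible enolisation at C1 and C3 moves each ester from the face crowded by two cis aryl groups to the opposite face and should end at the all-trans isomer, the most stable arrangement of 2,4-diarylcyclobutane-1,3-dicarboxylates; exchange at the benzyl ester is degenerate with benzyloxide and the tert-butyl ester is expected to resist it.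

Step 8
Reactants: 14 1-benzyl 3-tert-butyl (1R,2R,3S,4S)-4-[3,4-bis(benzyloxy)phenyl]-2-[4-(benzyloxy)phenyl]cyclobutane-1,3-dicarboxylate
Product: 15 1-benzyl hydrogen (1R,2S,3S,4R)-4-[3,4-bis(benzyloxy)phenyl]-2-[4-(benzyloxy)phenyl]cyclobutane-1,3-dicarboxylate (same all-trans geometry as 14; racemic)
Conditions: CF3CO2H/CH2Cl2 (1:4), 0 °C → rt
Reagents that add atoms: none
Why: Acidolysis of the tert-butyl ester (E1 loss of 2-methylpropene) frees the C3 carboxyl while the benzyl ester and benzyl ethers are stable to brief exposure, and no stereocentre is involved.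

Step 9
Reactants: 16 (R)-3-(3,4-dihydroxyphenyl)lactic acid (danshensu)
Product: 17 benzyl (2R)-3-[3,4-bis(benzyloxy)phenyl]-2-hydroxypropanoate
Conditions: BnBr (3.3 equiv), K2CO3 (3.5 equiv), DMF, 0 °C → rt
Reagents that add atoms: benzyl bromide, BrCc1ccccc1
Why: Carbonate deprotonates only the carboxylic acid and the two phenols, which are benzylated (carboxylate alkylation and Williamson etherification), while the secondary alcohol stays free and its stereocentre is untouched.

Step 10
Reactants: 15 1-benzyl hydrogen (1R,2S,3S,4R)-4-[3,4-bis(benzyloxy)phenyl]-2-[4-(benzyloxy)phenyl]cyclobutane-1,3-dicarboxylate (racemic); 17 benzyl (2R)-3-[3,4-bis(benzyloxy)phenyl]-2-hydroxypropanoate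
Product: 18 1-benzyl 3-{(2R)-1-(benzyloxy)-3-[3,4-bis(benzyloxy)phenyl]-1-oxopropan-2-yl} (1R,2R,3S,4S)-4-[3,4-bis(benzyloxy)phenyl]-2-[4-(benzyloxy)phenyl]cyclobutane-1,3-dicarboxylate
Conditions: EDC·HCl (1.5 equiv), DMAP (1 equiv), CH2Cl2, 0 °C → rt; chromatography on SiO2 to remove the ring diastereomer
Reagents that add atoms: none
Why: Steglich esterification through the acylpyridinium ion acylates the alcohol oxygen with retention at the lactate carbon, and since racemic 15 meets enantiopure 17 two diastereomeric esters should form, of which 18 (ring configuration of the target) is separated by chromatography from the (1S,2S,3R,4R) ring isomer that arises from the other enantiomer of 15, this being the point where the absolute configuration of the ring is fixed.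

Step 11
Reactants: 18 1-benzyl 3-{(2R)-1-(benzyloxy)-3-[3,4-bis(benzyloxy)phenyl]-1-oxopropan-2-yl} (1R,2R,3S,4S)-4-[3,4-bis(benzyloxy)phenyl]-2-[4-(benzyloxy)phenyl]cyclobutane-1,3-dicarboxylate
Product: 19 (1R,2R,3S,4S)-3-{[(1R)-1-carboxy-2-(3,4-dihydroxyphenyl)ethoxy]carbonyl}-4-(3,4-dihydroxyphenyl)-2-(4-hydroxyphenyl)cyclobutane-1-carboxylic acid
Conditions: H2 (1 atm), 10% Pd/C, THF/EtOAc, rt
Reagents that add atoms: none
Why: Hydrogenolysis of the five benzyl ethers and the two benzyl esters under neutral conditions should leave the ester link to the lactate (its C–O carbon is not benzylic), the cyclobutane and all stereocentres untouched.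

Compound list
1 | methyl 3,4-bis(benzyloxy)benzoate | COC(=O)c1ccc(OCc2ccccc2)c(OCc2ccccc2)c1 | starting material
2 | tert-butyl acetate | CC(=O)OC(C)(C)C | starting material
3 | lithium enolate of tert-butyl acetate (lithium 1-tert-butoxyethenolate) | [Li+].[O-]C(=C)OC(C)(C)C | intermediate
4 | tert-butyl 3-[3,4-bis(benzyloxy)phenyl]-3-oxopropanoate | CC(C)(C)OC(=O)CC(=O)c1ccc(OCc2ccccc2)c(OCc2ccccc2)c1 | intermediate
5 | 1-(benzyloxy)-4-iodobenzene | Ic1ccc(OCc2ccccc2)cc1 | starting material
6 | ethyl propiolate | C#CC(=O)OCC | starting material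
7 | ethyl 3-[4-(benzyloxy)phenyl]prop-2-ynoate | CCOC(=O)C#Cc1ccc(OCc2ccccc2)cc1 | intermediate
8 | 1-tert-butyl 5-ethyl 2-[3,4-bis(benzyloxy)benzoyl]-3-[4-(benzyloxy)phenyl]pent-3-enedioate (E/Z mixture, present as its potassium enolate) | CCOC(=O)C=C(c1ccc(OCc2ccccc2)cc1)C(C(=O)OC(C)(C)C)C(=O)c1ccc(OCc2ccccc2)c(OCc2ccccc2)c1 | intermediate
9 | tert-butyl 6-[3,4-bis(benzyloxy)phenyl]-4-[4-(benzyloxy)phenyl]-2-oxo-2H-pyran-5-carboxylate | O=c1cc(-c2ccc(OCc3ccccc3)cc2)c(C(=O)OC(C)(C)C)c(-c2ccc(OCc3ccccc3)c(OCc3ccccc3)c2)o1 | intermediate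
10 | tert-butyl (1R,4S)-1-[3,4-bis(benzyloxy)phenyl]-5-[4-(benzyloxy)phenyl]-3-oxo-2-oxabicyclo[2.2.0]hex-5-ene-6-carboxylate (cis-fused; racemic) | O=C1O[C@]2(c3ccc(OCc4ccccc4)c(OCc4ccccc4)c3)C(C(=O)OC(C)(C)C)=C(c3ccc(OCc4ccccc4)cc3)[C@H]12 | intermediate
11 | tert-butyl 1-[3,4-bis(benzyloxy)phenyl]-5-[4-(benzyloxy)phenyl]-3-oxo-2-oxabicyclo[2.2.0]hexane-6-carboxylate (cis-fused; 5-aryl and 6-ester on the face that carries the lactone ring; racemic) | O=C1O[C@]2(c3ccc(OCc4ccccc4)c(OCc4ccccc4)c3)[C@H](C(=O)OC(C)(C)C)[C@H](c3ccc(OCc4ccccc4)cc3)[C@H]12 | intermediate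
12 | 3-tert-butyl hydrogen (1S,2R,3R,4S)-4-(3,4-dihydroxyphenyl)-2-(4-hydroxyphenyl)cyclobutane-1,3-dicarboxylate (all-cis; racemic) | OC(=O)[C@H]1[C@@H](c2ccc(O)cc2)[C@@H](C(=O)OC(C)(C)C)[C@H]1c1ccc(O)c(O)c1 | intermediate
13 | 1-benzyl 3-tert-butyl (1S,2R,3R,4S)-4-[3,4-bis(benzyloxy)phenyl]-2-[4-(benzyloxy)phenyl]cyclobutane-1,3-dicarboxylate (all-cis; racemic) | O=C(OCc5ccccc5)[C@H]1[C@@H](c2ccc(OCc3ccccc3)cc2)[C@@H](C(=O)OC(C)(C)C)[C@H]1c1ccc(OCc2ccccc2)c(OCc2ccccc2)c1 | intermediate
14 | 1-benzyl 3-tert-butyl (1R,2R,3S,4S)-4-[3,4-bis(benzyloxy)phenyl]-2-[4-(benzyloxy)phenyl]cyclobutane-1,3-dicarboxylate (all-trans; racemic) | O=C(OCc5ccccc5)[C@@H]1[C@@H](c2ccc(OCc3ccccc3)cc2)[C@H](C(=O)OC(C)(C)C)[C@H]1c1ccc(OCc2ccccc2)c(OCc2ccccc2)c1 | intermediate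
15 | 1-benzyl hydrogen (1R,2S,3S,4R)-4-[3,4-bis(benzyloxy)phenyl]-2-[4-(benzyloxy)phenyl]cyclobutane-1,3-dicarboxylate (all-trans; racemic) | O=C(OCc5ccccc5)[C@@H]1[C@@H](c2ccc(OCc3ccccc3)cc2)[C@H](C(=O)O)[C@H]1c1ccc(OCc2ccccc2)c(OCc2ccccc2)c1 | intermediate
16 | (R)-3-(3,4-dihydroxyphenyl)lactic acid (danshensu) | O[C@H](Cc1ccc(O)c(O)c1)C(=O)O | starting material
17 | benzyl (2R)-3-[3,4-bis(benzyloxy)phenyl]-2-hydroxypropanoate | O[C@H](Cc1ccc(OCc2ccccc2)c(OCc2ccccc2)c1)C(=O)OCc1ccccc1 | intermediate
18 | 1-benzyl 3-{(2R)-1-(benzyloxy)-3-[3,4-bis(benzyloxy)phenyl]-1-oxopropan-2-yl} (1R,2R,3S,4S)-4-[3,4-bis(benzyloxy)phenyl]-2-[4-(benzyloxy)phenyl]cyclobutane-1,3-dicarboxylate | O=C(OCc5ccccc5)[C@@H]1[C@@H](c2ccc(OCc3ccccc3)cc2)[C@H](C(=O)O[C@H](Cc2ccc(OCc3ccccc3)c(OCc3ccccc3)c2)C(=O)OCc2ccccc2)[C@H]1c1ccc(OCc2ccccc2)c(OCc2ccccc2)c1 | intermediate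
19 | (1R,2R,3S,4S)-3-{[(1R)-1-carboxy-2-(3,4-dihydroxyphenyl)ethoxy]carbonyl}-4-(3,4-dihydroxyphenyl)-2-(4-hydroxyphenyl)cyclobutane-1-carboxylic acid | O=C(O)[C@@H]1[C@@H](c2ccc(O)cc2)[C@H](C(=O)O[C@H](Cc2ccc(O)c(O)c2)C(=O)O)[C@H]1c1ccc(O)c(O)c1 | target

Total step count: 11 steps.
Longest linear sequence: 9 steps (steps 1, 3, 4, 5, 6, 7, 8, 10, 11).

Steps most likely to fail

Step 4. The excited state of the donor-substituted diaryl pyrone may relax without closing or dimerise, and the lactone may reopen thermally or ionise at its electron-rich benzylic C–O bond before it is reduced. The fallback drops the photochemistry on the aryl-laden pyrone and attaches the aryl groups to a preformed cyclobutane by directed C–H arylation; it sets out from iodide 5 and comes back at 14. Commercial 3-oxabicyclo[3.1.1]heptane-2,4-dione (the cyclic anhydride of cis-cyclobutane-1,3-dicarboxylic acid) is opened with KOtBu in THF to cis-3-(tert-butoxycarbonyl)cyclobutane-1-carboxylic acid F1, which EDC·HCl and 2-(methylsulfanyl)aniline convert into the anilide tert-butyl cis-3-{[2-(methylsulfanyl)phenyl]carbamoyl}cyclobutane-1-carboxylate F2. Pd(OAc)2 (catalytic), Ag2CO3 and pivalic acid in (CF3)2CHOH at 90 °C with 5 should arylate the ring C–H bond cis to the directing amide and give the all-cis monoaryl amide F3. LiOtBu in toluene at 50 °C then epimerises only the ester-bearing carbon (the amide is protected as its anion) to the trans-ester monoaryl amide F4, which clears the second β-position. Commercial 1,2-bis(benzyloxy)benzene is iodinated (N-iodosuccinimide, catalytic CF3CO2H, MeCN) to 1,2-bis(benzyloxy)-4-iodobenzene F5, and a second arylation of F4 with F5 under the same conditions gives the diaryl amide F6, both aryl groups cis to the amide. Boc2O/DMAP in MeCN gives the N-Boc anilide F7, and NaOBn in BnOH/THF cleaves this activated amide to the benzyl ester and equilibrates the last α-carbon, which returns racemic 14.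

Step 5. Facial control may be lost: hydrogen delivery to the alkene from the concave face, or C–O cleavage with retention, would leave the two aryl groups trans to each other, which no later epimerisation can repair. The fallback separates the two reductions and cuts the C–O bond ionically instead of on the metal surface; it sets out from 10 and comes back at 13. Hydrogenation of 10 over Rh/Al2O3 (H2, 1 atm, EtOAc), a catalyst with little tendency to hydrogenolyse benzylic C–O bonds or benzyl ethers, should stop at the saturated lactone 11, which is isolated. Et3SiH with BF3·OEt2 in CH2Cl2 at −78 °C then ionises the lactone to a benzylic cation, planar and stabilised by the para-benzyloxy group, and should deliver hydride to its open face, opposite the three substituents on the other side, to give the all-cis tris(benzyloxy) acid F8. BnBr/K2CO3 in DMF esterifies F8 to 13.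

Step 10. Acyl transfer from the hindered acid to the weakly nucleophilic α-hydroxy ester may be slow, and 18 may not separate cleanly on silica from its ring diastereomer. The fallback moves the resolution ahead of the coupling; it sets out from racemic 14 and comes back at 14 as a single enantiomer. The enantiomers of 14 are separated by preparative chromatography on a chiral stationary phase (for example amylose tris(3,5-dimethylphenylcarbamate) on silica) and the (1R,2R,3S,4S) enantiomer is taken through step 8. Compound 18 should then form as a single diastereomer, so the coupling can be forced with excess 17 and longer time without a separation problem; no new compound is made (F0).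

Further compounds
F1 | step 4 | cis-3-(tert-butoxycarbonyl)cyclobutane-1-carboxylic acid | OC(=O)[C@H]1C[C@@H](C(=O)OC(C)(C)C)C1
F2 | step 4 | tert-butyl cis-3-{[2-(methylsulfanyl)phenyl]carbamoyl}cyclobutane-1-carboxylate | CSc1ccccc1NC(=O)[C@H]1C[C@@H](C(=O)OC(C)(C)C)C1
F3 | step 4 | tert-butyl 2-[4-(benzyloxy)phenyl]-3-{[2-(methylsulfanyl)phenyl]carbamoyl}cyclobutane-1-carboxylate, all-cis, racemic | CSc1ccccc1NC(=O)[C@H]1[C@@H](c2ccc(OCc3ccccc3)cc2)[C@@H](C(=O)OC(C)(C)C)C1
F4 | step 4 | tert-butyl 2-[4-(benzyloxy)phenyl]-3-{[2-(methylsulfanyl)phenyl]carbamoyl}cyclobutane-1-carboxylate, ester trans to aryl, amide cis to aryl, racemic | CSc1ccccc1NC(=O)[C@H]1[C@@H](c2ccc(OCc3ccccc3)cc2)[C@H](C(=O)OC(C)(C)C)C1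
F5 | step 4 | 1,2-bis(benzyloxy)-4-iodobenzene | Ic1ccc(OCc2ccccc2)c(OCc2ccccc2)c1
F6 | step 4 | tert-butyl 4-[3,4-bis(benzyloxy)phenyl]-2-[4-(benzyloxy)phenyl]-3-{[2-(methylsulfanyl)phenyl]carbamoyl}cyclobutane-1-carboxylate, amide cis to both aryl groups, ester trans to both, racemic | CSc1ccccc1NC(=O)[C@H]1[C@@H](c2ccc(OCc3ccccc3)cc2)[C@H](C(=O)OC(C)(C)C)[C@H]1c1ccc(OCc2ccccc2)c(OCc2ccccc2)c1
F7 | step 4 | tert-butyl 4-[3,4-bis(benzyloxy)phenyl]-2-[4-(benzyloxy)phenyl]-3-{(tert-butoxycarbonyl)[2-(methylsulfanyl)phenyl]carbamoyl}cyclobutane-1-carboxylate, same relative configuration as F6, racemic | CSc1ccccc1N(C(=O)OC(C)(C)C)C(=O)[C@H]1[C@@H](c2ccc(OCc3ccccc3)cc2)[C@H](C(=O)OC(C)(C)C)[C@H]1c1ccc(OCc2ccccc2)c(OCc2ccccc2)c1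
F8 | step 5 | 3-tert-butyl hydrogen 4-[3,4-bis(benzyloxy)phenyl]-2-[4-(benzyloxy)phenyl]cyclobutane-1,3-dicarboxylate, all-cis, racemic | OC(=O)[C@H]1[C@@H](c2ccc(OCc3ccccc3)cc2)[C@@H](C(=O)OC(C)(C)C)[C@H]1c1ccc(OCc2ccccc2)c(OCc2ccccc2)c1
F0 | step 10 | none | none
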